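## The problem

Robustaol A (17) is a diarylmethane: two fully substituted phloroglucinol rings joined by one methylene carbon between C4 of ring A and C1' of ring B. It has no stereocentre, so nothing has to be controlled or relayed stereochemically, and the whole difficulty is regiochemical. Ring A needs its three oxygens told apart: the C1 oxygen, wedged between the C2 methyl and the C6 isobutyryl group, is a methyl ether, while C3 and C5 are free phenols. Ring B carries two different acyl-type groups, formyl at C3' and isovaleryl at C5', on either side of the C4' hydroxyl and at fixed positions relative to the bridge. Substitution of a symmetric phloroglucinol would therefore have to distinguish equivalent sites. The compound is also fragile. Once both rings are free phenols the bridge can break and scramble through quinone methides in acid or base, the methyl ether ortho to the ketone is exposed to chelating Lewis acids, the formyl group can be reduced, and the polyphenols oxidise in base. The enabling feature is that C6'–C1'–C2'–C3'–C4'–C5' and the isovaleryl chain form one unbroken chain with oxygen on every second carbon (C6', C2', C4', acyl carbonyl). Ring B is thus a folded 3,5,7-trioxo ester primed by isovalerate, with the bridge on the ester α-carbon. Closing C5'–C6' by Claisen condensation builds ring B with everything in place except the formyl group, and the chain can be stored as a 4-hydroxy-2-pyranone whose C3 is the future C1'.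

## Retrosynthesis

**17 to 16.** The last bonds cut are the two benzyl–oxygen bonds at C3 and C5 of ring A. Ring A is kept as its bis(benzyl ether) to the end because an etherified ring A cannot form a quinone methide, which protects the bridge through every basic and acidic step. The forward reaction must remove two hindered aryl benzyl ethers without touching the C1 methyl ether (ortho to a ketone) or the aldehyde.

**16 to 14.** The C3'–CHO bond is cut next. C3' is the only aromatic CH in 14, so the formylation has no regiochemical choice. The formyl group could not be carried through a methoxide-mediated polyketone cyclisation, so it must come after ring closure. The forward reaction must be an electrophilic formylation that leaves the benzyl ethers and the bridge alone.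

**14 to 12 (through 13).** Here the C5'–C6' bond is cut and ring B disappears. The neighbouring cut, the bridge bond C1'–CH2 (Friedel–Crafts union of two phloroglucinols), would need a ring B nucleophile with two reactive positions and would expose free phenols to acid. Opening ring B instead gives triketo ester 13, handled as pyranone 12, in which the arylmethyl group already sits on the carbon that becomes C1'. The precursor has one aromatic ring fewer. The forward reaction must close by Claisen, not aldol, condensation.

**12 to 7 and 10 (through 11).** The bond between pyranone C3 and the benzylic carbon is cut, dividing the molecule into halves of similar size. Benzylation with a halide would give O- and C-alkylation mixtures. Reductive alkylation with aldehyde 7 uses the one strongly acidic carbon of 10 and forms only the C–C bond. The forward reaction must condense at C3 and reduce alkylidene 11 before a second pyranone adds to it.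

**10 to 8 and 9.** The bond between the 6-methyl carbon of the pyranone and the isovaleryl carbonyl is cut. Both pieces are catalogue compounds, and the dianion of 8 reacts at the methyl carbon, so the forward reaction is a single C-acylation.

**7 to 6, 4, 3, then 1 and 2.** Ring A is taken apart in the order O–CH3, C–CHO, two O–benzyl bonds, C–acyl. Acylation of 1 comes first because its two free positions are equivalent. In 3 the hydroxyl between the ketone and the C-methyl group is chelated and buttressed, so double benzylation should leave exactly the oxygen that must become the methyl ether (4). Formylation of the last CH (6) and methylation (7) then follow without any choice of site. The forward sequence asks for one site-selective step, the benzylation.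

## Roads not taken

**Alternative 1:** Ring A is cut at C4–C5 and C2–C3 and built by a Danheiser benzannulation. Heating 3-methoxy-2-methylcyclobut-2-en-1-one A1 with the siloxyalkyne A2 (the triisopropylsilyl ynol ether carrying the tribenzylated ring B on its propargylic carbon) gives a vinylketene that adds the alkyne. The adduct reopens and closes by a six-electron electrocyclisation to phenol A3.
- Merits: the three oxygens of ring A emerge differentiated (methyl ether, silyl ether, free phenol) by construction, under neutral thermal conditions. This is better than the chosen plan, which relies on a site-selective benzylation (step 2).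
- Weak points: neither A1 nor A2 is a catalogue compound and each needs its own short synthesis. After the key step three carbon substituents are still missing: the isobutyryl group at C6, and the isovaleryl and formyl groups on a symmetric tris(benzyloxy) ring B with two equivalent positions. Introducing two different acyl groups there would require Friedel–Crafts chemistry on a benzyl-protected diarylmethane.
- Comparison: the chosen plan sets against the cleaner oxygen pattern a ring B whose substitution is fixed by the Claisen closure, leaving one formylation at the only free CH.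

**Alternative 2:** The three C–O bonds of ring B are cut. Ring B is carried as the 2,4,6-trifluoro-3-isovalerylphenyl unit of A4, and sodium benzyloxide displaces all three fluorides, each ortho or para to the ketone, to give pentabenzyl ether A5.
- Merits: convergent, avoids any polyketone or free polyphenol before the end, and fixes the ring B pattern by the position of the halogens. The endgame from A5 (formylation, global debenzylation) is as short as the chosen one, and no hindered aldehyde condensation is needed.
- Weak points: each benzyloxy group introduced deactivates the ring for the next substitution, so the third displacement is the slowest. Benzyloxide can enolise the isovaleryl ketone, which cancels its activating effect. The doubly benzylic methylene of A4 is acidified by the fluoroarene. A4 still requires the complete ring A half and a separate union with the fluoroarene, and five benzyl ethers must be removed next to the sensitive methyl ether.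
- Comparison: the chosen key step is an intramolecular closure driven by aromatisation, not three intermolecular substitutions of falling rate, and its oxygens come from a cheap pyranone.

**Alternative 3:** Ring A is cut at C3–C4 and C1–C6 in a formal (3+3) cyclocondensation. TiCl4 promotes acylation of the terminal carbon of the bis(silyl enol ether) A7 by 3,3-dimethoxy-2-methylprop-2-enoyl chloride A6. The central carbon then adds to the ketene acetal carbon with loss of methanol, giving A8 with ring A complete.
- Merits: methyl ether, C-methyl, both phenols and the isobutyryl group of ring A are placed from acyclic pieces with no selective O-alkylation. In this respect it is superior to step 2 of the chosen plan.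
- Weak points: A6 is a moisture-sensitive ketene acetal acid chloride. Closure through carbon must beat closure through oxygen, which would give a pyranone. TiCl4 meets three benzyl ethers. As in Alternative 1, ring B of A8 still lacks both the isovaleryl and formyl groups at two equivalent positions, now next to a free resorcinol ring A that invites bridge scission.
- Comparison: the chosen plan accepts a less elegant ring A synthesis in exchange for a ring B that needs no differentiation of equivalent sites.

Key step: step 7

## Route

Assumption (step 2): of the two hydroxyls ortho to the ketone in 3, the one next to the ring hydrogen is taken to be benzylated before the one buttressed by the C-methyl group, as is usual for C-methylated phloroacylphenones.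

Remark: 11 (alkene geometry) and 13 (enol and chelate forms, labile α-centre) form as converging mixtures and 15 is racemic, so no configuration is specified for them.

Step 1
Reactants: 1 2,4,6-trihydroxytoluene; 2 isobutyryl chloride
Product: 3 1-(2,4,6-trihydroxy-3-methylphenyl)-2-methylpropan-1-one
Conditions: AlCl3, PhNO2/CH2Cl2, 0 °C to rt; aq. HCl
Reagents that add atoms: none
Why: Friedel–Crafts C-acylation of the electron-rich ring; the two free positions of 1 are equivalent and the first acyl group deactivates the ring toward a second acylation.

Step 2
Reactants: 3 1-(2,4,6-trihydroxy-3-methylphenyl)-2-methylpropan-1-one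
Product: 4 1-[4,6-bis(benzyloxy)-2-hydroxy-3-methylphenyl]-2-methylpropan-1-one
Conditions: BnBr (2.1 equiv), K2CO3, acetone, reflux
Reagents that add atoms: benzyl bromide, BrCc1ccccc1
Why: Williamson etherification with a weak base; the hydroxyl para to the ketone is most acidic and reacts first, then the less hindered ortho hydroxyl, leaving free the hydroxyl that is chelated to the ketone and buttressed by the C-methyl group.

Step 3
Reactants: 4 1-[4,6-bis(benzyloxy)-2-hydroxy-3-methylphenyl]-2-methylpropan-1-one
Product: 6 2,6-bis(benzyloxy)-4-hydroxy-3-methyl-5-(2-methylpropanoyl)benzaldehyde, via Vilsmeier iminium chloride 5 (not isolated)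
Conditions: POCl3, DMF, MeCN, 0 °C to rt; then H2O, 50 °C
Reagents that add atoms: N,N-dimethylformamide, CN(C)C=O; water, O
Why: Vilsmeier–Haack formylation at the only ring CH, para to the free hydroxyl and ortho to both benzyloxy groups; the conditions spare benzyl ethers, and the isopropyl ketone has a single hindered α-hydrogen, so reaction at the ketone should be slow.

Step 4
Reactants: 6 2,6-bis(benzyloxy)-4-hydroxy-3-methyl-5-(2-methylpropanoyl)benzaldehyde
Product: 7 2,6-bis(benzyloxy)-4-methoxy-3-methyl-5-(2-methylpropanoyl)benzaldehyde
Conditions: MeI, K2CO3, DMF, 40 °C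
Reagents that add atoms: iodomethane, CI
Why: Williamson O-methylation of the last phenol, made more acidic by the para formyl group; the ring is fully substituted, so only O-alkylation keeps it aromatic.

Step 5
Reactants: 8 4-hydroxy-6-methyl-2H-pyran-2-one; 9 methyl 3-methylbutanoate
Product: 10 4-hydroxy-6-(4-methyl-2-oxopentyl)-2H-pyran-2-one
Conditions: 8 (2 equiv), LiN(i-Pr)2 (4 equiv), THF, −78 to 0 °C; then 9 (1 equiv); aq. HCl
Reagents that add atoms: none
Why: Claisen-type C-acylation of the dianion of 8 (deprotonated at oxygen and at the 6-methyl group), which reacts at the methyl carbon; the dianion is used in twofold excess because the more acidic product consumes one equivalent as base.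

Step 6
Reactants: 7 2,6-bis(benzyloxy)-4-methoxy-3-methyl-5-(2-methylpropanoyl)benzaldehyde; 10 4-hydroxy-6-(4-methyl-2-oxopentyl)-2H-pyran-2-one
Product: 12 3-{[2,6-bis(benzyloxy)-4-methoxy-3-methyl-5-(2-methylpropanoyl)phenyl]methyl}-4-hydroxy-6-(4-methyl-2-oxopentyl)-2H-pyran-2-one, via arylidene pyrandione 11 (not isolated)
Conditions: Hantzsch ester (diethyl 2,6-dimethyl-1,4-dihydropyridine-3,5-dicarboxylate, 1.2 equiv), L-proline (20 mol %), CH2Cl2, rt
Reagents that add atoms: none
Why: organocatalytic three-component reductive alkylation: proline-catalysed Knoevenagel condensation at the most acidic carbon (C3 of the 4-hydroxypyranone) gives 11, which the Hantzsch ester reduces by conjugate hydride transfer; the two ortho benzyloxy groups disfavour addition of a second pyranone.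

Step 7
Reactants: 12 3-{[2,6-bis(benzyloxy)-4-methoxy-3-methyl-5-(2-methylpropanoyl)phenyl]methyl}-4-hydroxy-6-(4-methyl-2-oxopentyl)-2H-pyran-2-one
Product: 14 1-[3-{[2,6-bis(benzyloxy)-4-methoxy-3-methyl-5-(2-methylpropanoyl)phenyl]methyl}-2,4,6-trihydroxyphenyl]-3-methylbutan-1-one, via ring-opened triketo methyl ester 13 (not isolated)
Conditions: Mg(OMe)2 (excess), MeOH, reflux; then aq. HCl
Reagents that add atoms: none
Why: Methoxide on magnesium adds to the lactone carbonyl of 12 and opens it to the magnesium chelate of triketo ester 13. The carbon between the 5- and 7-keto groups of 13 (future C5'), the only doubly activated carbon that can reach the ester, attacks the ester carbonyl (future C6') in an intramolecular Claisen (Dieckmann-type) condensation; loss of methoxide and enolisation of the resulting cyclohexanetrione give aromatic ring B. The closest known reaction type is the Mg(OMe)2-mediated Claisen cyclisation of 3,5,7-trioxo esters and of their 6-(2-oxoalkyl)-4-hydroxy-2-pyranone forms to acylphloroglucinols. Ring B closes in the 6-(enolendo)-exo-trig mode, and aromatisation makes the closure irreversible. No stereocentre is created, and the labile centre at C2 of 13 disappears on aromatisation. The selectivity required is Claisen over aldol closure: magnesium chelation of the polyketone enolates favours attack on the ester, and the competing aldol from the arylmethyl-bearing carbon onto the isovaleryl ketone would give a quaternary centre that cannot aromatise and can revert. Ring A is inert here because all three of its oxygens are etherified, so it cannot form a quinone methide and the bridge cannot be cleaved by base, and its hindered isobutyryl ketone has no carbanion within reach.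

Step 8
Reactants: 14 1-[3-{[2,6-bis(benzyloxy)-4-methoxy-3-methyl-5-(2-methylpropanoyl)phenyl]methyl}-2,4,6-trihydroxyphenyl]-3-methylbutan-1-one
Product: 16 3-{[2,6-bis(benzyloxy)-4-methoxy-3-methyl-5-(2-methylpropanoyl)phenyl]methyl}-2,4,6-trihydroxy-5-(3-methylbutanoyl)benzaldehyde, via aryl chloro(methoxy)methane 15 (not isolated)
Conditions: Cl2CHOMe, TiCl4, CH2Cl2, −20 to 0 °C; then aq. HCl
Reagents that add atoms: dichloromethyl methyl ether, COC(Cl)Cl; water, O
Why: Rieche formylation; C3' is the only ring CH in the molecule and lies between two titanium-bound phenoxides, ring A is fully substituted, and low temperature limits attack of TiCl4 on the benzyl ethers.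

Step 9
Reactants: 16 3-{[2,6-bis(benzyloxy)-4-methoxy-3-methyl-5-(2-methylpropanoyl)phenyl]methyl}-2,4,6-trihydroxy-5-(3-methylbutanoyl)benzaldehyde
Product: 17 Robustaol A, 3-{[2,6-dihydroxy-4-methoxy-3-methyl-5-(2-methylpropanoyl)phenyl]methyl}-2,4,6-trihydroxy-5-(3-methylbutanoyl)benzaldehyde
Conditions: BCl3, C6HMe5, CH2Cl2, −78 °C; then H2O
Reagents that add atoms: none
Why: Lewis-acid debenzylation with BCl3 and pentamethylbenzene as benzyl cation scavenger; benzyl ethers cleave at −78 °C, well below the temperature needed for chelation-assisted cleavage of the methyl ether ortho to the ketone, and the scavenger prevents C-benzylation of the phenol rings.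

## Compound list

1 | 2,4,6-trihydroxytoluene | Cc1c(O)cc(O)cc1O | starting material
2 | isobutyryl chloride (2-methylpropanoyl chloride) | CC(C)C(Cl)=O | starting material
3 | 1-(2,4,6-trihydroxy-3-methylphenyl)-2-methylpropan-1-one | CC(C)C(=O)c1c(O)cc(O)c(C)c1O | intermediate
4 | 1-[4,6-bis(benzyloxy)-2-hydroxy-3-methylphenyl]-2-methylpropan-1-one | CC(C)C(=O)c1c(OCc2ccccc2)cc(OCc2ccccc2)c(C)c1O | intermediate
5 | {[2,6-bis(benzyloxy)-4-hydroxy-3-methyl-5-(2-methylpropanoyl)phenyl]methylidene}dimethylammonium chloride | C[N+](C)=Cc1c(OCc2ccccc2)c(C(=O)C(C)C)c(O)c(C)c1OCc1ccccc1.[Cl-] | intermediate (not isolated)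
6 | 2,6-bis(benzyloxy)-4-hydroxy-3-methyl-5-(2-methylpropanoyl)benzaldehyde | O=Cc1c(OCc2ccccc2)c(C(=O)C(C)C)c(O)c(C)c1OCc1ccccc1 | intermediate
7 | 2,6-bis(benzyloxy)-4-methoxy-3-methyl-5-(2-methylpropanoyl)benzaldehyde | O=Cc1c(OCc2ccccc2)c(C(=O)C(C)C)c(OC)c(C)c1OCc1ccccc1 | intermediate
8 | 4-hydroxy-6-methyl-2H-pyran-2-one | CC1=CC(O)=CC(=O)O1 | starting material
9 | methyl 3-methylbutanoate | COC(=O)CC(C)C | starting material
10 | 4-hydroxy-6-(4-methyl-2-oxopentyl)-2H-pyran-2-one | O=C1OC(CC(=O)CC(C)C)=CC(O)=C1 | intermediate
11 | 3-{[2,6-bis(benzyloxy)-4-methoxy-3-methyl-5-(2-methylpropanoyl)phenyl]methylidene}-6-(4-methyl-2-oxopentyl)-2H-pyran-2,4(3H)-dione (alkene geometry not defined) | O=C1OC(CC(=O)CC(C)C)=CC(=O)C1=Cc1c(OCc2ccccc2)c(C)c(OC)c(C(=O)C(C)C)c1OCc1ccccc1 | intermediate (not isolated)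
12 | 3-{[2,6-bis(benzyloxy)-4-methoxy-3-methyl-5-(2-methylpropanoyl)phenyl]methyl}-4-hydroxy-6-(4-methyl-2-oxopentyl)-2H-pyran-2-one | O=C1OC(CC(=O)CC(C)C)=CC(O)=C1Cc1c(OCc2ccccc2)c(C)c(OC)c(C(=O)C(C)C)c1OCc1ccccc1 | intermediate
13 | methyl 2-{[2,6-bis(benzyloxy)-4-methoxy-3-methyl-5-(2-methylpropanoyl)phenyl]methyl}-9-methyl-3,5,7-trioxodecanoate (racemic, present as its magnesium chelate) | COC(=O)C(Cc1c(OCc2ccccc2)c(C)c(OC)c(C(=O)C(C)C)c1OCc1ccccc1)C(=O)CC(=O)CC(=O)CC(C)C | intermediate (not isolated)
14 | 1-[3-{[2,6-bis(benzyloxy)-4-methoxy-3-methyl-5-(2-methylpropanoyl)phenyl]methyl}-2,4,6-trihydroxyphenyl]-3-methylbutan-1-one | CC(C)CC(=O)c1c(O)cc(O)c(Cc2c(OCc3ccccc3)c(C)c(OC)c(C(=O)C(C)C)c2OCc2ccccc2)c1O | intermediate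
15 | 1-[3-{[2,6-bis(benzyloxy)-4-methoxy-3-methyl-5-(2-methylpropanoyl)phenyl]methyl}-5-[chloro(methoxy)methyl]-2,4,6-trihydroxyphenyl]-3-methylbutan-1-one (racemic) | COC(Cl)c1c(O)c(C(=O)CC(C)C)c(O)c(Cc2c(OCc3ccccc3)c(C)c(OC)c(C(=O)C(C)C)c2OCc2ccccc2)c1O | intermediate (not isolated)
16 | 3-{[2,6-bis(benzyloxy)-4-methoxy-3-methyl-5-(2-methylpropanoyl)phenyl]methyl}-2,4,6-trihydroxy-5-(3-methylbutanoyl)benzaldehyde | O=Cc1c(O)c(C(=O)CC(C)C)c(O)c(Cc2c(OCc3ccccc3)c(C)c(OC)c(C(=O)C(C)C)c2OCc2ccccc2)c1O | intermediate
17 | Robustaol A, 3-{[2,6-dihydroxy-4-methoxy-3-methyl-5-(2-methylpropanoyl)phenyl]methyl}-2,4,6-trihydroxy-5-(3-methylbutanoyl)benzaldehyde | COc1c(C)c(O)c(Cc2c(O)c(C=O)c(O)c(C(=O)CC(C)C)c2O)c(O)c1C(=O)C(C)C | target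

## Step count and risk

Total steps: 9. Longest linear sequence: 8 steps (steps 1, 2, 3, 4, 6, 7, 8, 9; step 5 is the one-step side branch).

**Step 7 (key step).** The most likely failure is that, after the lactone opens, methoxide attacks one of the chain ketones and the polyketone fragments by retro-Claisen cleavage, or the chain re-closes to a pyranone. The cause would be the branched α-carbon next to the ester, which slows the Claisen attack. The fallback sets out from 10 and 7 and comes back at 14. Pyranone 10, which lacks the branch, is cyclised with Mg(OMe)2 in methanol to 3-methyl-1-(2,4,6-trihydroxyphenyl)butan-1-one F1. Aldehyde 7 is reduced with NaBH4 (MeOH/THF, 0 °C; the hindered ketone should survive) to 1-[2,4-bis(benzyloxy)-3-(hydroxymethyl)-6-methoxy-5-methylphenyl]-2-methylpropan-1-one F2. Acid-catalysed Friedel–Crafts benzylation (catalytic p-toluenesulfonic acid, CH2Cl2/MeCN) of an excess of F1 by F2 at one of its two equivalent ring positions then gives 14. The Claisen folding of ring B is retained and only the order of ring closure and bridge formation changes.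

**Step 2.** The risk is poor site selectivity in the second benzylation (reaction at the hydroxyl next to the C-methyl group) together with over-benzylation, because both ortho hydroxyls can chelate the ketone and differ only sterically. The fallback sets out from 1 and comes back at 7. Vilsmeier–Haack formylation of 1 gives 2,4,6-trihydroxy-3-methylbenzaldehyde F3. Mono-O-methylation (Me2SO4, 1 equiv, K2CO3, acetone) at the only non-chelated hydroxyl, para to the formyl group, gives 2,6-dihydroxy-4-methoxy-3-methylbenzaldehyde F4. TiCl4-mediated Friedel–Crafts acylation with 2 at the single free position gives 2,6-dihydroxy-4-methoxy-3-methyl-5-(2-methylpropanoyl)benzaldehyde F5, and double benzylation (BnBr, K2CO3, DMF, 60 °C) gives 7. In this order the methyl group goes onto the oxygen singled out electronically, not sterically.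

**Step 6.** The risk is slow Knoevenagel condensation of the doubly ortho-substituted, electron-rich aldehyde. During the delay the base- and heat-sensitive oxoalkyl side chain of 10 can cyclise or self-condense, so the reaction cannot simply be forced. The fallback sets out from 8 and 7 and comes back at 12. The same proline/Hantzsch ester reductive alkylation is run on the robust pyranone 8 (in excess, with heating if needed) to give 3-{[2,6-bis(benzyloxy)-4-methoxy-3-methyl-5-(2-methylpropanoyl)phenyl]methyl}-4-hydroxy-6-methyl-2H-pyran-2-one F6. The dianion of F6 (LiN(i-Pr)2, THF, −78 °C, with an extra equivalent for the hindered ring A ketone) is then acylated at the 6-methyl carbon with 9 to give 12.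

**Step 8.** The risk is chelation-assisted cleavage by TiCl4 of the ring A benzyl ether ortho to the ketone, with transfer of the benzyl group to C3', or acid scission of the bridge. The fallback sets out from 14 and comes back at 17. Hydrogenolysis (H2, Pd/C, EtOAc) removes both benzyl ethers while no aldehyde is present and gives 1-[3-{[2,6-dihydroxy-4-methoxy-3-methyl-5-(2-methylpropanoyl)phenyl]methyl}-2,4,6-trihydroxyphenyl]-3-methylbutan-1-one F7. Rieche formylation of F7 at its only ring CH then gives 17 directly, with no benzyl ether left to transfer.

**Step 9.** The risk is loss of the C1 methyl ether alongside debenzylation, because BCl3 chelated between the C6 ketone and the C1 oxygen is the classical reagent for cleaving such ethers if the temperature rises. The fallback sets out from 16 and comes back at 17. Catalytic hydrogenolysis (H2, Pd/C, EtOAc, rt, stopped after two equivalents of hydrogen) cannot cleave a methyl ether, and the strongly chelated formyl group is expected to be reduced only slowly. It makes no new compound.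

## Further compounds

F1 | step 7 | 3-methyl-1-(2,4,6-trihydroxyphenyl)butan-1-one | CC(C)CC(=O)c1c(O)cc(O)cc1O
F2 | step 7 | 1-[2,4-bis(benzyloxy)-3-(hydroxymethyl)-6-methoxy-5-methylphenyl]-2-methylpropan-1-one | OCc1c(OCc2ccccc2)c(C)c(OC)c(C(=O)C(C)C)c1OCc1ccccc1
F3 | step 2 | 2,4,6-trihydroxy-3-methylbenzaldehyde | Cc1c(O)cc(O)c(C=O)c1O
F4 | step 2 | 2,6-dihydroxy-4-methoxy-3-methylbenzaldehyde | COc1cc(O)c(C=O)c(O)c1C
F5 | step 2 | 2,6-dihydroxy-4-methoxy-3-methyl-5-(2-methylpropanoyl)benzaldehyde | COc1c(C)c(O)c(C=O)c(O)c1C(=O)C(C)C
F6 | step 6 | 3-{[2,6-bis(benzyloxy)-4-methoxy-3-methyl-5-(2-methylpropanoyl)phenyl]methyl}-4-hydroxy-6-methyl-2H-pyran-2-one | CC1=CC(O)=C(Cc2c(OCc3ccccc3)c(C)c(OC)c(C(=O)C(C)C)c2OCc2ccccc2)C(=O)O1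
F7 | step 8 | 1-[3-{[2,6-dihydroxy-4-methoxy-3-methyl-5-(2-methylpropanoyl)phenyl]methyl}-2,4,6-trihydroxyphenyl]-3-methylbutan-1-one | CC(C)CC(=O)c1c(O)cc(O)c(Cc2c(O)c(C)c(OC)c(C(=O)C(C)C)c2O)c1O
F0 | step 9 | none | none
A1 | alternative 1 | 3-methoxy-2-methylcyclobut-2-en-1-one | O=C1CC(OC)=C1C
A2 | alternative 1 | triisopropyl({3-[2,4,6-tris(benzyloxy)phenyl]prop-1-yn-1-yl}oxy)silane | CC(C)[Si](OC#CCc1c(OCc2ccccc2)cc(OCc2ccccc2)cc1OCc1ccccc1)(C(C)C)C(C)C
A3 | alternative 1 | 5-methoxy-4-methyl-2-{[2,4,6-tris(benzyloxy)phenyl]methyl}-3-[(triisopropylsilyl)oxy]phenol | COc1cc(O)c(Cc2c(OCc3ccccc3)cc(OCc4ccccc4)cc2OCc5ccccc5)c(O[Si](C(C)C)(C(C)C)C(C)C)c1C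
A4 | alternative 2 | 1-[2,4-bis(benzyloxy)-6-methoxy-5-methyl-3-{[2,4,6-trifluoro-3-(3-methylbutanoyl)phenyl]methyl}phenyl]-2-methylpropan-1-one | COc1c(C)c(OCc2ccccc2)c(Cc3c(F)cc(F)c(C(=O)CC(C)C)c3F)c(OCc4ccccc4)c1C(=O)C(C)C
A5 | alternative 2 | 1-[2,4,6-tris(benzyloxy)-3-{[2,6-bis(benzyloxy)-4-methoxy-3-methyl-5-(2-methylpropanoyl)phenyl]methyl}phenyl]-3-methylbutan-1-one | COc1c(C)c(OCc2ccccc2)c(Cc3c(OCc5ccccc5)cc(OCc6ccccc6)c(C(=O)CC(C)C)c3OCc7ccccc7)c(OCc4ccccc4)c1C(=O)C(C)C
A6 | alternative 3 | 3,3-dimethoxy-2-methylprop-2-enoyl chloride | COC(OC)=C(C)C(Cl)=O
A7 | alternative 3 | bis(trimethylsilyl enol ether) of 6-methyl-1-[2,4,6-tris(benzyloxy)phenyl]heptane-3,5-dione (alkene geometry not defined) | CC(C)C(O[Si](C)(C)C)=CC(O[Si](C)(C)C)=CCc1c(OCc2ccccc2)cc(OCc2ccccc2)cc1OCc1ccccc1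
A8 | alternative 3 | 1-[2,4-dihydroxy-6-methoxy-5-methyl-3-{[2,4,6-tris(benzyloxy)phenyl]methyl}phenyl]-2-methylpropan-1-one | COc1c(C)c(O)c(Cc2c(OCc3ccccc3)cc(OCc4ccccc4)cc2OCc5ccccc5)c(O)c1C(=O)C(C)C
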